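**Assumption and convention (one line):** the SMILES is read as (3R,4R,5R,10R) with a (2S,3R) epoxy ester, i.e. 3α-acyloxy, 4β-acetoxy (trans-diaxial), 5α-H, 10β-CH3; eudesmane locants are used for all bicycles (ring A = C1–C5 and C10, ring B = C5–C10, C11 on C7; before the ring expansion C9 is absent and C8 is bonded to C10), and β is the face of the C10 methyl group.

## Retrosynthetic overview

1. Target ⇒ singlet-oxygen ene reaction on the 7(11)-en-8-one (C11–OOH, Δ6) as the last step.
2. ⇒ one-flask anti-diacyloxylation of the Δ3 olefin of eudesma-3,7(11)-dien-8-one: acetate to C4, the silver salt of (2S,3R)-2,3-dimethyloxirane-2-carboxylic acid to C3 (acid from tiglyl alcohol by asymmetric epoxidation and oxidation).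
3. ⇒ C7=C11 by aldol condensation of a trans-decalin-8-one with acetone.
4. ⇒ ring B by one-carbon ring expansion of a trans-hydrindan-8-one (1,2-shift of quaternary C10; C9 is inserted between C10 and C8).
5. ⇒ hydrindane from 2-methylcyclopentane-1,3-dione and ethyl vinyl ketone; ring order: cyclopentane (given) → ring A (amino-acid-catalysed annulation sets C10, reductive 1,3-transposition sets C5) → ring B (five to six).

## Route

Step 1
Reactants: 1 (E)-2-methylbut-2-en-1-ol (tiglyl alcohol)
Product: 2 [(2R,3R)-2,3-dimethyloxiran-2-yl]methanol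
Conditions: Ti(Oi-Pr)4 (5 mol%), D-(−)-diisopropyl tartrate (7 mol%), t-BuOOH, 4 Å MS, CH2Cl2, −20 °C
Reagents that add atoms: tert-butyl hydroperoxide, CC(C)(C)OO
Why: Katsuki–Sharpless asymmetric epoxidation of an (E)-trisubstituted allylic alcohol; the D-(−)-tartrate catalyst gives the (2R,3R)-epoxide (the mirror image of the L-(+)-tartrate product), which sets both side-chain stereocentres.

Step 2
Reactants: 2 [(2R,3R)-2,3-dimethyloxiran-2-yl]methanol
Product: 4 silver (2S,3R)-2,3-dimethyloxirane-2-carboxylate, via epoxy acid 3 (not isolated)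
Conditions: RuCl3·xH2O (2 mol%), NaIO4, CCl4/MeCN/H2O, 0 → 23 °C; extract; then Ag2O (0.5 equiv), H2O/MeCN, dark, 23 °C; dry in vacuo over P2O5
Reagents that add atoms: water, O; silver oxide Ag2O, [Ag]O[Ag]
Why: Sharpless RuCl3/NaIO4 oxidation of the primary epoxy alcohol to the acid leaves the oxirane and both stereocentres untouched (C2 changes from R to S only through CIP priorities), and neutralisation with Ag2O gives the dry silver salt needed in step 9.

Step 3
Reactants: 5 2-methylcyclopentane-1,3-dione; 6 pent-1-en-3-one (ethyl vinyl ketone)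
Product: 8 (7aS)-4,7a-dimethyl-2,3,7,7a-tetrahydro-1H-indene-1,5(6H)-dione, via triketone 7 (not isolated)
Conditions: H2O, 75 °C; evaporate; then L-phenylalanine (1 equiv), 1 M HClO4 (0.4 equiv), MeCN, 80 °C; recrystallise
Reagents that add atoms: none
Why: Michael addition followed by the amino-acid-catalysed Hajos–Parrish–Eder–Sauer–Wiechert aldol condensation, in which L-phenylalanine (better than proline for ethyl-ketone triketones) selects one of the two enantiotopic ring carbonyls and sets C10 as S in 8 (10R in the target); ee is raised by recrystallisation.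

Step 4
Reactants: 8 (7aS)-4,7a-dimethyl-2,3,7,7a-tetrahydro-1H-indene-1,5(6H)-dione
Product: 9 (1S,5S,7aS)-4,7a-dimethyl-2,3,5,6,7,7a-hexahydro-1H-indene-1,5-diol
Conditions: NaBH4, CeCl3·7H2O, MeOH, −20 → 0 °C
Reagents that add atoms: none
Why: Luche reduction delivers hydride 1,2 from the α face (anti to the angular methyl) to give the 3β allylic alcohol; the saturated C8 ketone is reduced too (8β-OH, reoxidised in step 6), so no selectivity between the two carbonyls is needed.

Step 5
Reactants: 9 (1S,5S,7aS)-4,7a-dimethyl-2,3,5,6,7,7a-hexahydro-1H-indene-1,5-diol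
Product: 12 (1S,3aS,7aS)-4,7a-dimethyl-2,3,3a,6,7,7a-hexahydro-1H-inden-1-ol, via sulfonylhydrazine adduct 10 (not isolated), via allylic diazene 11 (not isolated)
Conditions: PPh3, DEAD, 2-nitrobenzenesulfonylhydrazide (NBSH), N-methylmorpholine/THF, −30 °C; then 23 °C
Reagents that add atoms: none
Why: Myers reductive 1,3-transposition: the Mitsunobu reaction with NBSH inverts C3 (3β-OH to 3α-N; the neopentyl 8β-OH is too hindered to react), loss of sulfinic acid gives the 3α-diazene, and its retro-ene loss of N2 delivers H to C5 on the α face, which sets the trans ring fusion (5α-H) and moves the olefin to Δ3.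

Step 6
Reactants: 12 (1S,3aS,7aS)-4,7a-dimethyl-2,3,3a,6,7,7a-hexahydro-1H-inden-1-ol
Product: 13 (3aS,7aS)-4,7a-dimethyl-2,3,3a,6,7,7a-hexahydro-1H-inden-1-one
Conditions: Dess–Martin periodinane, CH2Cl2, 23 °C
Reagents that add atoms: none
Why: Dess–Martin oxidation of the hindered secondary alcohol; the neighbouring C10 is quaternary and C5 is not α to the new ketone, so nothing can epimerise, and the trisubstituted olefin is inert.

Step 7
Reactants: 13 (3aS,7aS)-4,7a-dimethyl-2,3,3a,6,7,7a-hexahydro-1H-inden-1-one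
Product: 17 (4aR,8aR)-5,8a-dimethyl-3,4,4a,7,8,8a-hexahydro-1H-naphthalen-2-one, via lithium alkoxide 14 (not isolated), via oxido carbenoid 15 (not isolated), via lithium enolate 16 (not isolated)
Conditions: CH2Br2, lithium 2,2,6,6-tetramethylpiperidide (LiTMP), THF, −78 °C; then n-BuLi, −78 → 0 °C; then H2O
Reagents that add atoms: dibromomethane, BrCBr
Why: Nozaki–Yamamoto β-oxido carbenoid ring expansion: LiCHBr2 adds to the ketone from the α face, Br/Li exchange gives the carbenoid, and the more substituted, quaternary C10 shifts with retention to the carbenoid carbon as LiBr leaves (the opposite regiochemistry to diazomethane), which inserts C9 between C10 and C8 and gives the trans-decalin-8-one with C5 and C10 untouched.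

Step 8
Reactants: 17 (4aR,8aR)-5,8a-dimethyl-3,4,4a,7,8,8a-hexahydro-1H-naphthalen-2-one
Product: 20 eudesma-3,7(11)-dien-8-one, via zinc aldolate 18 (not isolated), via mesylate 19 (not isolated)
Conditions: LiN(i-Pr)2 (LDA), THF, −78 °C; ZnCl2; acetone, −78 → −40 °C; then MsCl, −40 → 0 °C; DBU, 23 °C
Reagents that add atoms: acetone, CC(C)=O
Why: kinetic deprotonation goes to C7 because C9 is neopentyl beside quaternary C10 (as in 10-methyl-trans-2-decalones), the zinc-mediated aldol addition to acetone is followed by mesylation and E1cB elimination to the conjugated isopropylidene ketone, and no acid is used that could move the Δ3 olefin.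

Step 9
Reactants: 20 eudesma-3,7(11)-dien-8-one; 4 silver (2S,3R)-2,3-dimethyloxirane-2-carboxylate
Product: 23 4β-acetoxy-3α-[(2S,3R)-2,3-dimethyloxirane-2-carbonyloxy]-5α-eudesm-7(11)-en-8-one, via iodoacetate 21 (not isolated), via acetoxonium ion 22 (not isolated)
Conditions: I2 (1.0 equiv), AgOAc (1.0 equiv), CH2Cl2, −20 → 0 °C, dark; then 4 (1.5 equiv), 4 Å MS, PhMe, 50 °C
Reagents that add atoms: silver acetate, CC(=O)[O-].[Ag+]
Why: Proposed new method: a programmed hetero-Prévost anti-1,2-diacyloxylation with two different carboxylates — AcOI (from I2/AgOAc) forms the iodonium ion on the open α face and acetate opens it at tertiary C4 from the β face (Markovnikov and trans-diaxial) to 21; silver carboxylate 4 then removes iodide with anchimeric help from the antiperiplanar 4β-acetate to give the cis-fused acetoxonium ion 22, which the epoxy carboxylate opens by SN2 at secondary C3 from the α face (again trans-diaxial), so the acetate stays on O4, both C–O bonds are formed and C3 (R) and C4 (R) are set in one flask, while the electron-poor enone olefin does not react; the closest known reactions are the Prévost trans-dibenzoyloxylation (one carboxylate only) and the Woodward cis-hydroxylation, which pass through the same 1,3-dioxolan-2-ylium ions.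

Step 10
Reactants: 23 4β-acetoxy-3α-[(2S,3R)-2,3-dimethyloxirane-2-carbonyloxy]-5α-eudesm-7(11)-en-8-one
Product: 24 4β-acetoxy-3α-[(2S,3R)-2,3-dimethyloxirane-2-carbonyloxy]-11-hydroperoxy-5α-eudesm-6-en-8-one (target)
Conditions: O2, hν (white LED), tetraphenylporphyrin (1 mol%), CH2Cl2, −20 °C
Reagents that add atoms: dioxygen, O=O
Why: Schenck ene reaction of singlet oxygen with an s-cis α-alkylidene ketone, which follows the gem rule (as with pulegone-type 2-isopropylidenecyclohexanones): oxygen bonds to the β-carbon C11 and the allylic hydrogen is taken from C6, giving the tertiary hydroperoxide and the Δ6-en-8-one without touching any stereocentre; isomeric 7-hydroperoxy-11-enes would be minor and separable.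

## Compound list

1 | (E)-2-methylbut-2-en-1-ol (tiglyl alcohol) | C/C=C(\C)CO | starting material
2 | [(2R,3R)-2,3-dimethyloxiran-2-yl]methanol | OC[C@@]1(C)O[C@@H]1C | intermediate
3 | (2S,3R)-2,3-dimethyloxirane-2-carboxylic acid | OC(=O)[C@@]1(C)O[C@@H]1C | intermediate
4 | silver (2S,3R)-2,3-dimethyloxirane-2-carboxylate | [Ag+].[O-]C(=O)[C@@]1(C)O[C@@H]1C | intermediate
5 | 2-methylcyclopentane-1,3-dione | CC1C(=O)CCC1=O | starting material
6 | pent-1-en-3-one (ethyl vinyl ketone) | CCC(=O)C=C | starting material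
7 | 2-methyl-2-(3-oxopentyl)cyclopentane-1,3-dione (triketone) | CCC(=O)CCC1(C)C(=O)CCC1=O | intermediate
8 | (7aS)-4,7a-dimethyl-2,3,7,7a-tetrahydro-1H-indene-1,5(6H)-dione | CC1=C2CCC(=O)[C@@]2(C)CCC1=O | intermediate
9 | (1S,5S,7aS)-4,7a-dimethyl-2,3,5,6,7,7a-hexahydro-1H-indene-1,5-diol (3β,8β-diol, Δ4) | CC1=C2CC[C@H](O)[C@@]2(C)CC[C@@H]1O | intermediate
10 | sulfonylhydrazine adduct: 9 with the 3β-OH replaced by 3α-N(NH2)SO2(2-nitrophenyl) | CC1=C2CC[C@H](O)[C@@]2(C)CC[C@H]1N(N)S(=O)(=O)c1ccccc1[N+](=O)[O-] | intermediate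
11 | allylic diazene: 9 with the 3β-OH replaced by 3α-N=NH | CC1=C2CC[C@H](O)[C@@]2(C)CC[C@H]1N=N | intermediate
12 | (1S,3aS,7aS)-4,7a-dimethyl-2,3,3a,6,7,7a-hexahydro-1H-inden-1-ol (Δ3, 5α-H, 8β-OH) | CC1=CCC[C@]2(C)[C@@H](O)CC[C@@H]12 | intermediate
13 | (3aS,7aS)-4,7a-dimethyl-2,3,3a,6,7,7a-hexahydro-1H-inden-1-one | CC1=CCC[C@]2(C)C(=O)CC[C@@H]12 | intermediate
14 | lithium alkoxide of the 8α-dibromomethyl-8β-ol adduct of 13 | CC1=CCC[C@]2(C)[C@]([O-])(C(Br)Br)CC[C@@H]12.[Li+] | intermediate
15 | β-oxido carbenoid (8β-OLi, 8α-CH(Li)Br; carbenoid carbon configurationally labile) | CC1=CCC[C@]2(C)[C@]([O-])(C([Li])Br)CC[C@@H]12.[Li+] | intermediate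
16 | lithium Δ8(9)-enolate of 17 | CC1=CCC[C@]2(C)C=C([O-])CC[C@@H]12.[Li+] | intermediate
17 | (4aR,8aR)-5,8a-dimethyl-3,4,4a,7,8,8a-hexahydro-1H-naphthalen-2-one (Δ3, 5α-H, 10β-CH3, 8-one) | CC1=CCC[C@]2(C)CC(=O)CC[C@@H]12 | intermediate
18 | zinc aldolate: 17 bearing 7β-C(CH3)2OZnCl | CC1=CCC[C@]2(C)CC(=O)[C@@H](C(C)(C)O[Zn]Cl)C[C@@H]12 | intermediate
19 | mesylate: 17 bearing 7β-C(CH3)2OSO2CH3 | CC1=CCC[C@]2(C)CC(=O)[C@@H](C(C)(C)OS(C)(=O)=O)C[C@@H]12 | intermediate
20 | eudesma-3,7(11)-dien-8-one [(4aR,8aR)-5,8a-dimethyl-3-(propan-2-ylidene)-3,4,4a,7,8,8a-hexahydro-1H-naphthalen-2-one] | CC1=CCC[C@]2(C)CC(=O)C(=C(C)C)C[C@@H]12 | intermediate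
21 | 4β-acetoxy-3α-iodo-5α-eudesm-7(11)-en-8-one | CC(=O)O[C@]1(C)[C@@H]2CC(=C(C)C)C(=O)C[C@@]2(C)CC[C@H]1I | intermediate
22 | acetoxonium ion: 3β,4β-(2-methyl-1,3-dioxolan-2-ylium) on the 7(11)-en-8-one | CC1=[O+][C@]2(C)[C@@H]3CC(=C(C)C)C(=O)C[C@@]3(C)CC[C@@H]2O1 | intermediate
23 | 4β-acetoxy-3α-[(2S,3R)-2,3-dimethyloxirane-2-carbonyloxy]-5α-eudesm-7(11)-en-8-one (3R,4R,5R,10R) | CC(=O)O[C@]1(C)[C@@H]2CC(=C(C)C)C(=O)C[C@@]2(C)CC[C@H]1OC(=O)[C@@]1(C)O[C@@H]1C | intermediate
24 | 4β-acetoxy-3α-[(2S,3R)-2,3-dimethyloxirane-2-carbonyloxy]-11-hydroperoxy-5α-eudesm-6-en-8-one (3R,4R,5R,10R) | CC(=O)O[C@]1(C)[C@@H]2C=C(C(C)(C)OO)C(=O)C[C@@]2(C)CC[C@H]1OC(=O)[C@@]1(C)O[C@@H]1C | target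

## Step count and risks

Total steps: 10. Longest linear sequence: 8 (steps 3–10); the side chain (steps 1–2) joins in step 9.

Steps most likely to fail:

**Step 9 (the new hetero-Prévost reaction).** Possible failures are acetate scrambling, opening of 22 at C4, elimination, or silver-induced opening of the glycidate. The fallback uses known chemistry and sets out from 20. m-CPBA, NaHCO3, CH2Cl2, 0 °C epoxidises only the electron-rich Δ3 olefin, from the α face, to give 3α,4α-epoxy-5α-eudesm-7(11)-en-8-one F1. Acetolysis (AcOH, 40 °C) opens it trans-diaxially at tertiary C4 to 4β-acetoxy-3α-hydroxy-5α-eudesm-7(11)-en-8-one F2. Yamaguchi esterification of F2 with acid 3 (taken before the Ag2O treatment of step 2; 2,4,6-trichlorobenzoyl chloride, Et3N, DMAP, PhMe) comes back to the route at 23.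

**Step 7 (ring expansion).** Possible failures are enolisation instead of addition at the neopentyl ketone, or migration of C7 instead of C10. The fallback replaces the anionic carbenoid by a cationic thionium semipinacol and sets out from 13. (PhS)2CHLi (from bis(phenylthio)methane and n-BuLi, THF, −78 °C) adds to give the 8α-[bis(phenylthio)methyl]-8β-ol F3. (CuOTf)2·C6H6 and i-Pr2NEt in benzene at 45 °C ionise one C–S bond, and the more substituted C10 shifts to give the 9-phenylthio-trans-decalin-8-one F4. Al(Hg) in aqueous THF removes the sulfur and comes back at 17.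

**Step 5 (Myers transposition).** Possible failures are elimination of the activated allylic alcohol to a diene or partial reaction at the 8-OH.

## Further compounds

F1 | step 9 | 3α,4α-epoxy-5α-eudesm-7(11)-en-8-one | C[C@]12[C@@H]3CC(=C(C)C)C(=O)C[C@@]3(C)CC[C@H]1O2
F2 | step 9 | 4β-acetoxy-3α-hydroxy-5α-eudesm-7(11)-en-8-one | CC(=O)O[C@]1(C)[C@@H]2CC(=C(C)C)C(=O)C[C@@]2(C)CC[C@H]1O
F3 | step 7 | 8α-[bis(phenylthio)methyl]-8β-ol adduct of 13 | CC1=CCC[C@]2(C)[C@](O)(C(Sc3ccccc3)Sc3ccccc3)CC[C@@H]12
F4 | step 7 | 9-phenylthio derivative of 17 (C9 epimers) | CC1=CCC[C@]2(C)C(Sc3ccccc3)C(=O)CC[C@@H]12
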